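**Retrosynthetic overview**
1. The pyran ring is closed last, by 6-endo-dig hydroalkoxylation of a hydroxymethyl group onto the enyne of a 2-(hydroxymethyl)-3-alkynylcyclohexenone.
2. That enynone comes from a cyclohexenone by 1,2-addition of an (E)-pentenynyl lithium and oxidative 1,3-transposition; the OCH2 carbon comes from a Morita–Baylis–Hillman hydroxymethylation.
3. Both stereocentres are set together by a desymmetrising, metal-free NHC-catalysed boryl conjugate addition/oxidation of a prochiral p-quinol ester.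
4. The p-quinol ester is made by oxidative dearomatisation of p-cresol with the hindered benzoic acid as nucleophile, so the tertiary ester C–O bond is formed at the ring carbon.
5. Ring order: the carbocycle is the p-cresol ring; the pyran is formed in the final step.

Assumption: the SMILES is read as (6R,7S) with the 6-OH trans to the 7-acyloxy group and cis to the 7-methyl; atom labels C1, O2, C3, C4, C4a, C5–C8, C8a of the 1H-isochromene target are used for the corresponding atoms of all intermediates.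

**Step 1**
Reactants: 1 3-methoxy-5-methylphenol
Product: 3 4-hydroxy-2-methoxy-6-methylbenzaldehyde, via aryl iminium chloride 2 (not isolated)
Conditions: POCl3 (1.2 equiv), DMF, 0 °C → rt; then H2O, 50 °C
Reagents that add atoms: N,N-dimethylformamide CN(C)C=O (formyl carbon); water O (formyl oxygen)
Why: Vilsmeier–Haack formylation attacks the position para to the free OH (also ortho to OMe and Me, the most activated site) and hydrolysis of iminium salt 2 gives the aldehyde; the minor ortho-hydroxy isomer is removed by chromatography.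

**Step 2**
Reactants: 3 4-hydroxy-2-methoxy-6-methylbenzaldehyde
Product: 4 2-methoxy-6-methyl-4-[(triisopropylsilyl)oxy]benzaldehyde
Conditions: TIPSCl (1.2 equiv), imidazole (2.5 equiv), DMF, rt
Reagents that add atoms: chlorotriisopropylsilane CC(C)[Si](Cl)(C(C)C)C(C)C
Why: Imidazole-assisted silylation of the phenol; the bulky TIPS ether is the aryl silyl ether best able to survive the mildly basic steps that follow and is removed with the other silyl groups at the end.

**Step 3**
Reactants: 4 2-methoxy-6-methyl-4-[(triisopropylsilyl)oxy]benzaldehyde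
Product: 5 2-methoxy-6-methyl-4-[(triisopropylsilyl)oxy]benzoic acid
Conditions: NaClO2, NaH2PO4, 2-methylbut-2-ene, t-BuOH/H2O, 0 °C → rt
Reagents that add atoms: sodium chlorite [Na+].[O-]Cl=O
Why: Pinnick oxidation: chlorous acid adds to the aldehyde and fragments to the acid while 2-methylbut-2-ene scavenges HOCl, so the electron-rich ring and silyl ether survive and no hydrolysis of a di-ortho-substituted benzoate is needed.

**Step 4**
Reactants: 5 2-methoxy-6-methyl-4-[(triisopropylsilyl)oxy]benzoic acid; 6 4-methylphenol (p-cresol)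
Product: 8 1-methyl-4-oxocyclohexa-2,5-dien-1-yl 2-methoxy-6-methyl-4-[(triisopropylsilyl)oxy]benzoate, via bis(aroyloxy)iodobenzene 7 (not isolated)
Conditions: PhI(OAc)2 (1.05 equiv), 5 (2.2 equiv), PhCl, 45 °C, 20 mbar (AcOH removed); then 6 (1.0 equiv), MeCN, −20 → 0 °C
Reagents that add atoms: none
Why: Hypervalent-iodine oxidative dearomatisation (Wessely-type p-quinol ester formation): after ligand exchange to 7, p-cresol binds iodine and the carboxylate attacks the methyl-bearing para carbon with loss of PhI, so the hindered ester bond is made at carbon rather than by acyl substitution; 8 has a mirror plane and no stereocentre, and the second equivalent of 5 is recovered.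

**Step 5**
Reactants: 8 1-methyl-4-oxocyclohexa-2,5-dien-1-yl 2-methoxy-6-methyl-4-[(triisopropylsilyl)oxy]benzoate
Product: 10 (1R,6R)-6-hydroxy-1-methyl-4-oxocyclohex-2-en-1-yl 2-methoxy-6-methyl-4-[(triisopropylsilyl)oxy]benzoate, via β-boryl ketone 9 (not isolated)
Conditions: the appropriate enantiomer of trans-1-(2,6-diisopropylphenyl)-3-mesityl-4,5-diphenyl-4,5-dihydro-1H-imidazol-3-ium tetrafluoroborate (5 mol %), DBU (20 mol %), B2pin2 (1.1 equiv), MeOH (20 equiv), THF, 0 °C; then NaBO3·4H2O, THF/H2O, 0 °C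
Reagents that add atoms: sodium perborate tetrahydrate NaBO3·4H2O, written as its peroxoborate dimer [Na+].[Na+].O[B-]1(O)OO[B-](O)(O)OO1 (the C6 oxygen of 10); bis(pinacolato)diboron CC1(C)OB(OC1(C)C)B1OC(C)(C)C(C)(C)O1 (the boryl group of 9 only)
Why: Proposed new method: a desymmetrising enantioselective boryl conjugate addition to a prochiral 4,4-disubstituted cyclohexa-2,5-dienone under metal-free carbene catalysis, in which the chiral NHC binds one boron of B2pin2 and the polarised sp2–sp3 diboron adduct transfers its boryl group to one of the two enantiotopic β-carbons (catalyst control, fixing the absolute configuration of C6 and thereby of C7) on the ring face anti to the bulky, electron-withdrawing aroyloxy group (steric and polar Felkin–Anh control, fixing the trans C6–O/C7–O relation), MeOH protonates the enolate and releases the carbene, and perborate then converts C–B into C–OH with retention; the closest known reaction types are the NHC-catalysed enantioselective boryl conjugate addition to simple enones and transition-metal-mediated desymmetrisations of cyclohexadienones.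

**Step 6**
Reactants: 10 (1R,6R)-6-hydroxy-1-methyl-4-oxocyclohex-2-en-1-yl 2-methoxy-6-methyl-4-[(triisopropylsilyl)oxy]benzoate
Product: 11 (1R,6R)-6-hydroxy-3-(hydroxymethyl)-1-methyl-4-oxocyclohex-2-en-1-yl 2-methoxy-6-methyl-4-[(triisopropylsilyl)oxy]benzoate
Conditions: aq. HCHO (37%, 3 equiv), DMAP (0.3 equiv), THF/H2O, rt
Reagents that add atoms: formaldehyde C=O
Why: Morita–Baylis–Hillman reaction: DMAP adds reversibly to C8 of the only remaining enone, the enolate carbon C8a adds to formaldehyde and DMAP is expelled, installing C1 without touching C6 or C7 (the di-ortho-substituted benzoate resists migration to the free C6–OH).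

**Step 7**
Reactants: 11 (1R,6R)-6-hydroxy-3-(hydroxymethyl)-1-methyl-4-oxocyclohex-2-en-1-yl 2-methoxy-6-methyl-4-[(triisopropylsilyl)oxy]benzoate
Product: 12 (1R,6R)-6-[(tert-butyldimethylsilyl)oxy]-3-{[(tert-butyldimethylsilyl)oxy]methyl}-1-methyl-4-oxocyclohex-2-en-1-yl 2-methoxy-6-methyl-4-[(triisopropylsilyl)oxy]benzoate
Conditions: TBSOTf (2.6 equiv), 2,6-lutidine (4 equiv), CH2Cl2, −78 → −20 °C
Reagents that add atoms: tert-butyldimethylsilyl trifluoromethanesulfonate CC(C)(C)[Si](C)(C)OS(=O)(=O)C(F)(F)F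
Why: Silyl triflate/lutidine silylation of both hydroxyls (the C6–OH next to the quaternary centre needs the triflate), masking them for the organolithium and chromium steps.

**Step 8**
Reactants: 13 (E)-1-bromoprop-1-ene; 14 ethynyl(trimethyl)silane
Product: 15 trimethyl[(E)-pent-3-en-1-yn-1-yl]silane
Conditions: PdCl2(PPh3)2 (2 mol %), CuI (4 mol %), Et3N, THF, rt
Reagents that add atoms: none
Why: Sonogashira coupling proceeds with retention of the (E)-alkene geometry, and the silyl group makes the volatile enyne easy to handle.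

**Step 9**
Reactants: 12 (1R,6R)-6-[(tert-butyldimethylsilyl)oxy]-3-{[(tert-butyldimethylsilyl)oxy]methyl}-1-methyl-4-oxocyclohex-2-en-1-yl 2-methoxy-6-methyl-4-[(triisopropylsilyl)oxy]benzoate; 15 trimethyl[(E)-pent-3-en-1-yn-1-yl]silane
Product: 17 (1R,6R)-6-[(tert-butyldimethylsilyl)oxy]-3-{[(tert-butyldimethylsilyl)oxy]methyl}-4-hydroxy-1-methyl-4-[(E)-pent-3-en-1-yn-1-yl]cyclohex-2-en-1-yl 2-methoxy-6-methyl-4-[(triisopropylsilyl)oxy]benzoate (both C4 epimers), via lithium pentenynide 16 (not isolated)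
Conditions: 15 (1.5 equiv), MeLi·LiBr (1.4 equiv), THF, 0 °C → rt; then 12, THF, −78 °C; aq. NH4Cl
Reagents that add atoms: none
Why: MeLi cleaves the alkynyl–Si bond to give acetylide 16, which adds 1,2 to the enone carbonyl (C4a) at −78 °C faster than it enolises C5 or attacks the hindered benzoate; the new carbinol centre is an epimer mixture that is erased in the next step.

**Step 10**
Reactants: 17 (1R,6R)-6-[(tert-butyldimethylsilyl)oxy]-3-{[(tert-butyldimethylsilyl)oxy]methyl}-4-hydroxy-1-methyl-4-[(E)-pent-3-en-1-yn-1-yl]cyclohex-2-en-1-yl 2-methoxy-6-methyl-4-[(triisopropylsilyl)oxy]benzoate (both C4 epimers)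
Product: 18 (1S,6R)-6-[(tert-butyldimethylsilyl)oxy]-3-{[(tert-butyldimethylsilyl)oxy]methyl}-1-methyl-2-oxo-4-[(E)-pent-3-en-1-yn-1-yl]cyclohex-3-en-1-yl 2-methoxy-6-methyl-4-[(triisopropylsilyl)oxy]benzoate
Conditions: [C5H5NH][CrO3Cl] (3 equiv), 4 Å molecular sieves, CH2Cl2, rt
Reagents that add atoms: pyridinium chlorochromate [C5H5NH][CrO3Cl] c1cc[nH+]cc1.[O-][Cr](=O)(=O)Cl (the C8 carbonyl oxygen, delivered through the chromate ester)
Why: Babler–Dauben oxidative transposition: the chromate ester of the tertiary allylic alcohol undergoes a [3,3] shift to C8 and is oxidised there, giving the C8 ketone and the C4a=C8a double bond conjugated to the enyne; C6 and C7 are untouched (the C7 descriptor changes to S only because the CIP priorities change).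

**Step 11**
Reactants: 18 (1S,6R)-6-[(tert-butyldimethylsilyl)oxy]-3-{[(tert-butyldimethylsilyl)oxy]methyl}-1-methyl-2-oxo-4-[(E)-pent-3-en-1-yn-1-yl]cyclohex-3-en-1-yl 2-methoxy-6-methyl-4-[(triisopropylsilyl)oxy]benzoate
Product: 19 (1S,6R)-6-hydroxy-3-(hydroxymethyl)-1-methyl-2-oxo-4-[(E)-pent-3-en-1-yn-1-yl]cyclohex-3-en-1-yl 4-hydroxy-2-methoxy-6-methylbenzoate
Conditions: aq. HF (48%)/MeCN 1:9, 0 °C → rt
Reagents that add atoms: none
Why: Fluoride-driven cleavage of all three Si–O bonds under acidic conditions, chosen because base could cause retro-aldol (C6–OH/C8=O) or vinylogous elimination of the C6 oxygen.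

**Step 12**
Reactants: 19 (1S,6R)-6-hydroxy-3-(hydroxymethyl)-1-methyl-2-oxo-4-[(E)-pent-3-en-1-yn-1-yl]cyclohex-3-en-1-yl 4-hydroxy-2-methoxy-6-methylbenzoate
Product: 20 (6R,7S)-6-hydroxy-7-methyl-8-oxo-3-[(E)-prop-1-en-1-yl]-5,6,7,8-tetrahydro-1H-isochromen-7-yl 4-hydroxy-2-methoxy-6-methylbenzoate
Conditions: (Ph3P)AuNTf2 (2 mol %), CH2Cl2, rt
Reagents that add atoms: none
Why: Gold-catalysed 6-endo-dig hydroalkoxylation: (Ph3P)AuNTf2 activates the alkyne, the C1–OH attacks the distal carbon C3 (cation-stabilised by the propenyl group, whereas C4 sits on the electron-poor enone β-carbon) and protodeauration gives the dienyl ether; no stereocentre is touched.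

**Compound list**
1 | 3-methoxy-5-methylphenol | COc1cc(C)cc(O)c1 | starting material
2 | [(4-hydroxy-2-methoxy-6-methylphenyl)methylidene]dimethylazanium chloride | COc1cc(O)cc(C)c1C=[N+](C)C.[Cl-] | intermediate
3 | 4-hydroxy-2-methoxy-6-methylbenzaldehyde | COc1cc(O)cc(C)c1C=O | intermediate
4 | 2-methoxy-6-methyl-4-[(triisopropylsilyl)oxy]benzaldehyde | COc1cc(O[Si](C(C)C)(C(C)C)C(C)C)cc(C)c1C=O | intermediate
5 | 2-methoxy-6-methyl-4-[(triisopropylsilyl)oxy]benzoic acid | COc1cc(O[Si](C(C)C)(C(C)C)C(C)C)cc(C)c1C(=O)O | intermediate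
6 | 4-methylphenol (p-cresol) | Cc1ccc(O)cc1 | starting material
7 | bis{2-methoxy-6-methyl-4-[(triisopropylsilyl)oxy]benzoyloxy}(phenyl)-λ3-iodane | COc1cc(O[Si](C(C)C)(C(C)C)C(C)C)cc(C)c1C(=O)OI(OC(=O)c1c(C)cc(O[Si](C(C)C)(C(C)C)C(C)C)cc1OC)c1ccccc1 | intermediate
8 | 1-methyl-4-oxocyclohexa-2,5-dien-1-yl 2-methoxy-6-methyl-4-[(triisopropylsilyl)oxy]benzoate | CC1(OC(=O)c2c(C)cc(O[Si](C(C)C)(C(C)C)C(C)C)cc2OC)C=CC(=O)C=C1 | intermediate
9 | (1S,6R)-1-methyl-4-oxo-6-(4,4,5,5-tetramethyl-1,3,2-dioxaborolan-2-yl)cyclohex-2-en-1-yl 2-methoxy-6-methyl-4-[(triisopropylsilyl)oxy]benzoate | O=C1C=C[C@@](C)(OC(=O)c2c(C)cc(O[Si](C(C)C)(C(C)C)C(C)C)cc2OC)[C@H](B2OC(C)(C)C(C)(C)O2)C1 | intermediate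
10 | (1R,6R)-6-hydroxy-1-methyl-4-oxocyclohex-2-en-1-yl 2-methoxy-6-methyl-4-[(triisopropylsilyl)oxy]benzoate | O=C1C=C[C@@](C)(OC(=O)c2c(C)cc(O[Si](C(C)C)(C(C)C)C(C)C)cc2OC)[C@H](O)C1 | intermediate
11 | (1R,6R)-6-hydroxy-3-(hydroxymethyl)-1-methyl-4-oxocyclohex-2-en-1-yl 2-methoxy-6-methyl-4-[(triisopropylsilyl)oxy]benzoate | O=C1C(CO)=C[C@@](C)(OC(=O)c2c(C)cc(O[Si](C(C)C)(C(C)C)C(C)C)cc2OC)[C@H](O)C1 | intermediate
12 | (1R,6R)-6-[(tert-butyldimethylsilyl)oxy]-3-{[(tert-butyldimethylsilyl)oxy]methyl}-1-methyl-4-oxocyclohex-2-en-1-yl 2-methoxy-6-methyl-4-[(triisopropylsilyl)oxy]benzoate | O=C1C(CO[Si](C)(C)C(C)(C)C)=C[C@@](C)(OC(=O)c2c(C)cc(O[Si](C(C)C)(C(C)C)C(C)C)cc2OC)[C@H](O[Si](C)(C)C(C)(C)C)C1 | intermediate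
13 | (E)-1-bromoprop-1-ene | C/C=C/Br | starting material
14 | ethynyl(trimethyl)silane | C#C[Si](C)(C)C | starting material
15 | trimethyl[(E)-pent-3-en-1-yn-1-yl]silane | C/C=C/C#C[Si](C)(C)C | intermediate
16 | lithium (E)-pent-3-en-1-yn-1-ide | [Li]C#C/C=C/C | intermediate
17 | (1R,6R)-6-[(tert-butyldimethylsilyl)oxy]-3-{[(tert-butyldimethylsilyl)oxy]methyl}-4-hydroxy-1-methyl-4-[(E)-pent-3-en-1-yn-1-yl]cyclohex-2-en-1-yl 2-methoxy-6-methyl-4-[(triisopropylsilyl)oxy]benzoate (both C4 epimers) | C/C=C/C#CC1(O)C(CO[Si](C)(C)C(C)(C)C)=C[C@@](C)(OC(=O)c2c(C)cc(O[Si](C(C)C)(C(C)C)C(C)C)cc2OC)[C@H](O[Si](C)(C)C(C)(C)C)C1 | intermediate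
18 | (1S,6R)-6-[(tert-butyldimethylsilyl)oxy]-3-{[(tert-butyldimethylsilyl)oxy]methyl}-1-methyl-2-oxo-4-[(E)-pent-3-en-1-yn-1-yl]cyclohex-3-en-1-yl 2-methoxy-6-methyl-4-[(triisopropylsilyl)oxy]benzoate | C/C=C/C#CC1=C(CO[Si](C)(C)C(C)(C)C)C(=O)[C@@](C)(OC(=O)c2c(C)cc(O[Si](C(C)C)(C(C)C)C(C)C)cc2OC)[C@H](O[Si](C)(C)C(C)(C)C)C1 | intermediate
19 | (1S,6R)-6-hydroxy-3-(hydroxymethyl)-1-methyl-2-oxo-4-[(E)-pent-3-en-1-yn-1-yl]cyclohex-3-en-1-yl 4-hydroxy-2-methoxy-6-methylbenzoate | C/C=C/C#CC1=C(CO)C(=O)[C@@](C)(OC(=O)c2c(C)cc(O)cc2OC)[C@H](O)C1 | intermediate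
20 | (6R,7S)-6-hydroxy-7-methyl-8-oxo-3-[(E)-prop-1-en-1-yl]-5,6,7,8-tetrahydro-1H-isochromen-7-yl 4-hydroxy-2-methoxy-6-methylbenzoate | C/C=C/C1=CC2=C(CO1)C(=O)[C@@](C)(OC(=O)c1c(C)cc(O)cc1OC)[C@H](O)C2 | target

**Step count**
Total: 12 steps. Longest linear sequence: 11 steps (steps 1–7 and 9–12; step 8 is a one-step side branch).

**Three steps most likely to fail, with fallbacks**

Step 5 (the proposed new desymmetrisation). Three things can go wrong:
- the carbene–diboron nucleophile may give low enantiotopic-group selectivity on a dienone;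
- the β-boryl/β'-aroyloxy arrangement in 9 can eliminate and rearomatise to p-cresol;
- DBU/MeOH can nibble at the aryl silyl ether.

The fallback uses known chemistry and sets out from 8. Amine-salt (iminium) catalysed asymmetric nucleophilic epoxidation of the cyclic enone with aqueous H2O2 (9-amino-9-deoxy-epi-quinine bis(trifluoroacetate) 10 mol %, dioxane, 30 °C; hydroperoxide adds anti to the aroyloxy group) gives the mono-epoxide (1S,5R,6R)-5-methyl-2-oxo-7-oxabicyclo[4.1.0]hept-3-en-5-yl 2-methoxy-6-methyl-4-[(triisopropylsilyl)oxy]benzoate F1. Its Cα–O bond is then cleaved reductively with Na[PhSeB(OEt)3] (from PhSeSePh and NaBH4, EtOH, AcOH, 0 °C), a non-radical reduction that cannot expel the aroyloxy group, and the route is rejoined at 10.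

Step 6 (Morita–Baylis–Hillman on a hindered enone). The β-carbon C8 is neopentylic, so amine addition may be too slow, and base can dehydrate the β-hydroxy ketone back to 8 or hydroxymethylate C5. The fallback sets out from 10: α-iodination (I2, pyridine, CH2Cl2, rt) gives the iodoenone (1R,6R)-6-hydroxy-3-iodo-1-methyl-4-oxocyclohex-2-en-1-yl 2-methoxy-6-methyl-4-[(triisopropylsilyl)oxy]benzoate F2. Stille coupling with Bu3SnCH2OH (Pd(PPh3)4, dioxane, 80 °C) then rejoins the route at 11.

Step 10 (oxidative transposition). The [3,3] shift must deliver chromium to a carbon next to a quaternary centre, and competing dehydration or propargylic pathways are possible. The fallback sets out from 17 and separates the two events. Ph3SiOReO3 (5 mol %, Et2O, −40 → 0 °C) isomerises the tertiary alcohol to the conjugated secondary allylic alcohol (1R,6R)-6-[(tert-butyldimethylsilyl)oxy]-3-{[(tert-butyldimethylsilyl)oxy]methyl}-2-hydroxy-1-methyl-4-[(E)-pent-3-en-1-yn-1-yl]cyclohex-3-en-1-yl 2-methoxy-6-methyl-4-[(triisopropylsilyl)oxy]benzoate (both C2 epimers) F3. Dess–Martin periodinane (NaHCO3, CH2Cl2) then oxidises it, rejoining the route at 18.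

**Further compounds**
F1 | step 5 | (1S,5R,6R)-5-methyl-2-oxo-7-oxabicyclo[4.1.0]hept-3-en-5-yl 2-methoxy-6-methyl-4-[(triisopropylsilyl)oxy]benzoate | O=C1C=C[C@@](C)(OC(=O)c3c(C)cc(O[Si](C(C)C)(C(C)C)C(C)C)cc3OC)[C@@H]2O[C@H]12
F2 | step 6 | (1R,6R)-6-hydroxy-3-iodo-1-methyl-4-oxocyclohex-2-en-1-yl 2-methoxy-6-methyl-4-[(triisopropylsilyl)oxy]benzoate | O=C1C(I)=C[C@@](C)(OC(=O)c2c(C)cc(O[Si](C(C)C)(C(C)C)C(C)C)cc2OC)[C@H](O)C1
F3 | step 10 | (1R,6R)-6-[(tert-butyldimethylsilyl)oxy]-3-{[(tert-butyldimethylsilyl)oxy]methyl}-2-hydroxy-1-methyl-4-[(E)-pent-3-en-1-yn-1-yl]cyclohex-3-en-1-yl 2-methoxy-6-methyl-4-[(triisopropylsilyl)oxy]benzoate (both C2 epimers) | C/C=C/C#CC1=C(CO[Si](C)(C)C(C)(C)C)C(O)[C@@](C)(OC(=O)c2c(C)cc(O[Si](C(C)C)(C(C)C)C(C)C)cc2OC)[C@H](O[Si](C)(C)C(C)(C)C)C1
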